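**Retrosynthetic overview**
1. Last bond: C7–vinyl, made by Suzuki coupling of a 7-bromobenzodioxane with an (E)-β-boryl acrolein acetal (fragment 3). The acetal is hydrolysed in the work-up.
2. Only ring made: the 1,4-dioxane, closed at O1–C2 by intramolecular oxa-Michael (1,6-) addition of the ring A phenoxide to a syringyl p-quinone methide. Fluoride releases the quinone methide from a bis-silylated benzylic acetate, and the freed 4'-phenoxide is methylated in the same flask.
3. C2–aryl bond: 4-silyloxy-3,5-dimethoxyphenyllithium (fragment 2, from syringol) adds to an (S)-2-aryloxypropanal (fragment 1).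
4. Fragment 1: the O4–C3 bond comes from SN2 inversion of (R)-lactate triflate by 5-bromo-o-vanillin. The formyl group is a latent O1 phenol (Baeyer–Villiger) and the bromide is a placeholder for the enal.
5. Ring order: both benzene rings are bought and the dioxane ring is formed once, in step 10. C3 comes from the chiral pool and controls C2.

Assumption: the SMILES is read as the trans-(2S,3S) benzodioxane with an (E)-enal; the numbering used throughout is O1, C2 (aryl), C3 (methyl), O4, C5 (OMe), C7 (side chain).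

**Step 1**
Reactants: 1 o-vanillin (2-hydroxy-3-methoxybenzaldehyde)
Product: 2 5-bromo-2-hydroxy-3-methoxybenzaldehyde
Conditions: Br2 (1.05 equiv), NaOAc (1.1 equiv), AcOH, 0 °C → rt
Reagents that add atoms: bromine, BrBr
Why: Electrophilic aromatic bromination goes para to the free phenol, whose ortho sites carry CHO and OMe, so only C5 reacts, and no stereocentre is involved.

**Step 2**
Reactants: 3 methyl (R)-lactate
Product: 4 methyl (2R)-2-(trifluoromethylsulfonyloxy)propanoate
Conditions: Tf2O (1.1 equiv), 2,6-lutidine (1.2 equiv), CH2Cl2, −78 → 0 °C; short silica plug, used the same day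
Reagents that add atoms: trifluoromethanesulfonic anhydride, O=S(=O)(OS(=O)(=O)C(F)(F)F)C(F)(F)F
Why: O-Sulfonylation (triflation) breaks only the O–H bond, so the (R) centre is retained and a leaving group good enough for a cold SN2 on a hindered phenoxide is installed.

**Step 3**
Reactants: 2 5-bromo-2-hydroxy-3-methoxybenzaldehyde; 4 methyl (2R)-2-(trifluoromethylsulfonyloxy)propanoate
Product: 5 methyl (2S)-2-(4-bromo-2-formyl-6-methoxyphenoxy)propanoate
Conditions: K2CO3 (1.5 equiv), MeCN, 0 °C → rt
Reagents that add atoms: none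
Why: Williamson-type SN2 etherification displaces triflate with Walden inversion, (R) → (S), which sets C3 of the target, and the low temperature avoids ester enolisation and aldol attack on the ortho formyl group.

**Step 4**
Reactants: 5 methyl (2S)-2-(4-bromo-2-formyl-6-methoxyphenoxy)propanoate
Product: 7 methyl (2S)-2-(4-bromo-2-hydroxy-6-methoxyphenoxy)propanoate, via aryl formate 6 (not isolated)
Conditions: mCPBA (1.5 equiv), CH2Cl2, rt; wash aq. Na2S2O3/NaHCO3; then MeOH, Et3N (0.2 equiv), 0 °C → rt
Reagents that add atoms: mCPBA, OOC(=O)c1cccc(Cl)c1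
Why: In this Baeyer–Villiger oxidation the ortho-alkoxy-activated aryl group migrates to give formate 6, and amine-catalysed methanolysis then frees the O1 phenol without touching the methyl ester, the aryl bromide or C3.

**Step 5**
Reactants: 7 methyl (2S)-2-(4-bromo-2-hydroxy-6-methoxyphenoxy)propanoate
Product: 8 methyl (2S)-2-{4-bromo-2-[(tert-butyldimethylsilyl)oxy]-6-methoxyphenoxy}propanoate
Conditions: TBSCl (1.2 equiv), imidazole (2.5 equiv), DMF, rt, run directly on fresh 7
Reagents that add atoms: TBSCl, CC(C)(C)[Si](C)(C)Cl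
Why: Imidazole-promoted silylation of the phenol is much faster than lactonisation onto the ester, and it gives a group that survives hydride and aryllithium yet falls to fluoride in step 10.

**Step 6**
Reactants: 8 methyl (2S)-2-{4-bromo-2-[(tert-butyldimethylsilyl)oxy]-6-methoxyphenoxy}propanoate
Product: 9 (2S)-2-{4-bromo-2-[(tert-butyldimethylsilyl)oxy]-6-methoxyphenoxy}propanal
Conditions: i-Bu2AlH (1.1 equiv), toluene/CH2Cl2, −78 °C; MeOH at −78 °C, aq. potassium sodium tartrate; used at once
Reagents that add atoms: none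
Why: Partial reduction of an α-aryloxy ester with one equivalent of i-Bu2AlH stops at the aldehyde level at −78 °C, and the neutral cold work-up leaves C3, the silyl ether and the bromide untouched.

**Step 7**
Reactants: 10 2,6-dimethoxyphenol (syringol)
Product: 11 4-bromo-2,6-dimethoxyphenol
Conditions: NBS (1.0 equiv), NaH (cat.), CHCl3/MeOH, −45 °C → rt
Reagents that add atoms: N-bromosuccinimide, O=C1CCC(=O)N1Br
Why: Electrophilic aromatic bromination under phenoxide control goes para to the oxygen, since both ortho positions are blocked, rather than ortho to a methoxy group.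

**Step 8**
Reactants: 11 4-bromo-2,6-dimethoxyphenol
Product: 12 (4-bromo-2,6-dimethoxyphenoxy)(tert-butyl)dimethylsilane
Conditions: TBSCl (1.3 equiv), imidazole (2.5 equiv), DMF, rt
Reagents that add atoms: TBSCl, CC(C)(C)[Si](C)(C)Cl
Why: Silyl ether formation masks the acidic phenol for the metalation, and the silyl ether later serves as the fluoride trigger for quinone methide release.

**Step 9**
Reactants: 12 (4-bromo-2,6-dimethoxyphenoxy)(tert-butyl)dimethylsilane; 9 (2S)-2-{4-bromo-2-[(tert-butyldimethylsilyl)oxy]-6-methoxyphenoxy}propanal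
Product: 15 (1RS,2S)-2-{4-bromo-2-[(tert-butyldimethylsilyl)oxy]-6-methoxyphenoxy}-1-{4-[(tert-butyldimethylsilyl)oxy]-3,5-dimethoxyphenyl}propyl acetate (both C1 epimers), via aryllithium 13 (not isolated), via lithium alkoxide 14 (not isolated)
Conditions: 12 (1.2 equiv), n-BuLi (1.15 equiv), THF, −78 °C, 30 min; 9 (1.0 equiv), −78 °C, 45 min; Ac2O (3 equiv), DMAP (0.1 equiv), −78 → 0 °C
Reagents that add atoms: acetic anhydride, CC(=O)OC(C)=O
Why: Bromine–lithium exchange, 1,2-addition of the aryllithium to the aldehyde (far faster at −78 °C than exchange with the ring A bromide) and in situ O-acetylation give the benzylic acetate, whose new centre forms as an epimer mixture that does not matter because step 10 planarises it.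

**Step 10**
Reactants: 15 (1RS,2S)-2-{4-bromo-2-[(tert-butyldimethylsilyl)oxy]-6-methoxyphenoxy}-1-{4-[(tert-butyldimethylsilyl)oxy]-3,5-dimethoxyphenyl}propyl acetate
Product: 18 (2S,3S)-7-bromo-5-methoxy-3-methyl-2-(3,4,5-trimethoxyphenyl)-2,3-dihydro-1,4-benzodioxine, via quinone methide 16 (not isolated), via phenol 17 (not isolated)
Conditions: n-Bu4NF (2.5 equiv, 1 M in THF), THF, 0 °C → rt, 1–2 h; then MeI (5 equiv), rt, 3 h; minor cis isomer removed by chromatography
Reagents that add atoms: iodomethane, CI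
Why: Fluoride strips both silyl groups and acetate leaves by 1,6-elimination to give p-quinone methide 16, whose exocyclic carbon is attacked by the neighbouring ring A phenoxide in a 6-exo-trig intramolecular oxa-Michael (1,6-conjugate) addition that rearomatises the syringyl ring; because this addition is reversible while the 4'-oxygen is free, the fixed (S) centre at C3 steers the new C2 centre to the diequatorial trans (2S,3S) arrangement, and SN2 O-methylation of 17 then locks it.

**Step 11**
Reactants: 19 3,3-diethoxyprop-1-yne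
Product: 20 2-[(E)-3,3-diethoxyprop-1-en-1-yl]-4,4,5,5-tetramethyl-1,3,2-dioxaborolane
Conditions: pinacolborane (1.1 equiv), Cp2ZrHCl (5 mol %), Et3N (10 mol %), neat, 60 °C
Reagents that add atoms: pinacolborane, [H]B1OC(C)(C)C(C)(C)O1
Why: Zirconocene-hydride-catalysed hydroboration is a syn, anti-Markovnikov addition, so only the (E)-vinylboronate forms and the acetal is untouched.

**Step 12**
Reactants: 18 (2S,3S)-7-bromo-5-methoxy-3-methyl-2-(3,4,5-trimethoxyphenyl)-2,3-dihydro-1,4-benzodioxine; 20 2-[(E)-3,3-diethoxyprop-1-en-1-yl]-4,4,5,5-tetramethyl-1,3,2-dioxaborolane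
Product: 22 (2E)-3-[(2S,3S)-5-methoxy-3-methyl-2-(3,4,5-trimethoxyphenyl)-2,3-dihydro-1,4-benzodioxin-7-yl]prop-2-enal (target), via diethyl acetal 21 (not isolated)
Conditions: Pd(dppf)Cl2 (5 mol %), K2CO3 (3 equiv), 1,4-dioxane/H2O 4:1, 85 °C; then 1 M HCl, THF, rt, 30 min
Reagents that add atoms: water, O
Why: Suzuki–Miyaura coupling transfers the vinyl group with retention of the E geometry, and the allylic acetal hydrolyses under acid too mild to ionise the benzylic ether, so C2 and C3, which can no longer open to a quinone methide after methylation, stay intact.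

**Compound list**
1 | o-vanillin (2-hydroxy-3-methoxybenzaldehyde) | COc1cccc(C=O)c1O | starting material
2 | 5-bromo-2-hydroxy-3-methoxybenzaldehyde | COc1cc(Br)cc(C=O)c1O | intermediate
3 | methyl (R)-lactate | C[C@@H](O)C(=O)OC | starting material
4 | methyl (2R)-2-(trifluoromethylsulfonyloxy)propanoate | C[C@@H](OS(=O)(=O)C(F)(F)F)C(=O)OC | intermediate
5 | methyl (2S)-2-(4-bromo-2-formyl-6-methoxyphenoxy)propanoate | C[C@H](Oc1c(C=O)cc(Br)cc1OC)C(=O)OC | intermediate
6 | methyl (2S)-2-[4-bromo-2-(formyloxy)-6-methoxyphenoxy]propanoate (aryl formate, not isolated) | C[C@H](Oc1c(OC=O)cc(Br)cc1OC)C(=O)OC | intermediate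
7 | methyl (2S)-2-(4-bromo-2-hydroxy-6-methoxyphenoxy)propanoate | C[C@H](Oc1c(O)cc(Br)cc1OC)C(=O)OC | intermediate
8 | methyl (2S)-2-{4-bromo-2-[(tert-butyldimethylsilyl)oxy]-6-methoxyphenoxy}propanoate | C[C@H](Oc1c(O[Si](C)(C)C(C)(C)C)cc(Br)cc1OC)C(=O)OC | intermediate
9 | (2S)-2-{4-bromo-2-[(tert-butyldimethylsilyl)oxy]-6-methoxyphenoxy}propanal | C[C@H](Oc1c(O[Si](C)(C)C(C)(C)C)cc(Br)cc1OC)C=O | intermediate
10 | 2,6-dimethoxyphenol (syringol) | COc1cccc(OC)c1O | starting material
11 | 4-bromo-2,6-dimethoxyphenol | COc1cc(Br)cc(OC)c1O | intermediate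
12 | (4-bromo-2,6-dimethoxyphenoxy)(tert-butyl)dimethylsilane | COc1cc(Br)cc(OC)c1O[Si](C)(C)C(C)(C)C | intermediate
13 | {4-[(tert-butyldimethylsilyl)oxy]-3,5-dimethoxyphenyl}lithium (not isolated) | [Li]c1cc(OC)c(O[Si](C)(C)C(C)(C)C)c(OC)c1 | intermediate
14 | lithium (1RS,2S)-2-{4-bromo-2-[(tert-butyldimethylsilyl)oxy]-6-methoxyphenoxy}-1-{4-[(tert-butyldimethylsilyl)oxy]-3,5-dimethoxyphenyl}propan-1-olate (not isolated) | C[C@H](Oc1c(O[Si](C)(C)C(C)(C)C)cc(Br)cc1OC)C([O-])c1cc(OC)c(O[Si](C)(C)C(C)(C)C)c(OC)c1.[Li+] | intermediate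
15 | (1RS,2S)-2-{4-bromo-2-[(tert-butyldimethylsilyl)oxy]-6-methoxyphenoxy}-1-{4-[(tert-butyldimethylsilyl)oxy]-3,5-dimethoxyphenyl}propyl acetate (C1 epimer mixture, C2 is S) | C[C@H](Oc1c(O[Si](C)(C)C(C)(C)C)cc(Br)cc1OC)C(OC(C)=O)c1cc(OC)c(O[Si](C)(C)C(C)(C)C)c(OC)c1 | intermediate
16 | 4-[(2S)-2-(4-bromo-2-hydroxy-6-methoxyphenoxy)propylidene]-2,6-dimethoxycyclohexa-2,5-dien-1-one (p-quinone methide, present as its phenoxide, not isolated) | C[C@H](Oc1c(O)cc(Br)cc1OC)C=C1C=C(OC)C(=O)C(OC)=C1 | intermediate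
17 | 4-[(2S,3S)-7-bromo-5-methoxy-3-methyl-2,3-dihydro-1,4-benzodioxin-2-yl]-2,6-dimethoxyphenol (trans, present as its tetrabutylammonium salt, not isolated) | COc1cc([C@@H]2Oc3cc(Br)cc(OC)c3O[C@H]2C)cc(OC)c1O | intermediate
18 | (2S,3S)-7-bromo-5-methoxy-3-methyl-2-(3,4,5-trimethoxyphenyl)-2,3-dihydro-1,4-benzodioxine (trans) | COc1cc([C@@H]2Oc3cc(Br)cc(OC)c3O[C@H]2C)cc(OC)c1OC | intermediate
19 | 3,3-diethoxyprop-1-yne | C#CC(OCC)OCC | starting material
20 | 2-[(E)-3,3-diethoxyprop-1-en-1-yl]-4,4,5,5-tetramethyl-1,3,2-dioxaborolane | CCOC(OCC)/C=C/B1OC(C)(C)C(C)(C)O1 | intermediate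
21 | (2S,3S)-7-[(E)-3,3-diethoxyprop-1-en-1-yl]-5-methoxy-3-methyl-2-(3,4,5-trimethoxyphenyl)-2,3-dihydro-1,4-benzodioxine (not isolated) | COc1cc([C@@H]2Oc3cc(/C=C/C(OCC)OCC)cc(OC)c3O[C@H]2C)cc(OC)c1OC | intermediate
22 | (2E)-3-[(2S,3S)-5-methoxy-3-methyl-2-(3,4,5-trimethoxyphenyl)-2,3-dihydro-1,4-benzodioxin-7-yl]prop-2-enal | COc1cc([C@@H]2Oc3cc(/C=C/C=O)cc(OC)c3O[C@H]2C)cc(OC)c1OC | target

**Total step count:** 12.
**Longest linear sequence:** 8 steps (1 → 3 → 4 → 5 → 6 → 9 → 10 → 12). The line that starts with step 2 is equally long. Steps 7, 8 and 11, and one of steps 1 and 2, lie off this line.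

**Three steps most likely to fail**

**Step 10.**
- Risks: quinone methide 16 could tautomerise to the enol ether under basic fluoride, which would erode C3. It could also pick up water, or the trans:cis ratio could be too low at the moment of methylation.
- Fallback: it sets out from 9 and comes back at 18. It closes the same O1–C2 bond on the O-methylated, cationic counterpart of the quinone methide, so no fluoride-generated base and no methylation are needed. Commercial 5-bromo-1,2,3-trimethoxybenzene and n-BuLi (THF, −78 °C) give 3,4,5-trimethoxyphenyllithium F1, which adds to 9 to give the silyl-protected carbinol F2. n-Bu4NF frees the ring A phenol to give the phenol carbinol F3. A sulfonic acid resin (Amberlyst 15) or catalytic TsOH in CH2Cl2 then ionises the benzylic alcohol. The phenol adds to the 4-methoxybenzylic cation under equilibrating conditions, which favour trans 18.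

**Step 9.**
- Risks: aldehyde 9 may epimerise, a little lithium–bromine exchange on ring A may occur, and the O1 silyl group may migrate to the new alkoxide before acetylation.
- Fallback: it sets out from 8 and comes back at 15. It replaces addition to the aldehyde by acylation followed by reduction. Ester 8 with MeNH(OMe)·HCl and i-PrMgCl (THF, −20 °C) gives the configurationally robust Weinreb amide F4. Aryllithium 13 (from 12) adds once at −78 °C to give the aryl ketone F5. Prompt reduction with NaBH4 (THF/MeOH, −20 °C) gives the carbinol F6. Ac2O, pyridine and DMAP convert this to 15.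

**Step 6.**
- Risks: over-reduction, or loss of configurational purity of 9 during work-up.
- Fallback: it sets out from 8 and comes back at 9. It gives up the partial reduction for a two-stage redox sequence. i-Bu2AlH (2.5 equiv, CH2Cl2, −78 → 0 °C) takes 8 fully to the primary alcohol F7. This compound is stable, can be purified and can be checked for enantiomeric purity. Dess–Martin periodinane buffered with NaHCO3 (CH2Cl2, 0 °C) then gives 9 just before use.

**Further compounds**
F1 | step 10 | 3,4,5-trimethoxyphenyllithium | [Li]c1cc(OC)c(OC)c(OC)c1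
F2 | step 10 | (1RS,2S)-2-{4-bromo-2-[(tert-butyldimethylsilyl)oxy]-6-methoxyphenoxy}-1-(3,4,5-trimethoxyphenyl)propan-1-ol | C[C@H](Oc1c(O[Si](C)(C)C(C)(C)C)cc(Br)cc1OC)C(O)c1cc(OC)c(OC)c(OC)c1
F3 | step 10 | 5-bromo-2-{[(1RS,2S)-1-hydroxy-1-(3,4,5-trimethoxyphenyl)propan-2-yl]oxy}-3-methoxyphenol | C[C@H](Oc1c(O)cc(Br)cc1OC)C(O)c1cc(OC)c(OC)c(OC)c1
F4 | step 9 | (2S)-2-{4-bromo-2-[(tert-butyldimethylsilyl)oxy]-6-methoxyphenoxy}-N-methoxy-N-methylpropanamide | C[C@H](Oc1c(O[Si](C)(C)C(C)(C)C)cc(Br)cc1OC)C(=O)N(C)OC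
F5 | step 9 | (2S)-2-{4-bromo-2-[(tert-butyldimethylsilyl)oxy]-6-methoxyphenoxy}-1-{4-[(tert-butyldimethylsilyl)oxy]-3,5-dimethoxyphenyl}propan-1-one | C[C@H](Oc1c(O[Si](C)(C)C(C)(C)C)cc(Br)cc1OC)C(=O)c1cc(OC)c(O[Si](C)(C)C(C)(C)C)c(OC)c1
F6 | step 9 | (1RS,2S)-2-{4-bromo-2-[(tert-butyldimethylsilyl)oxy]-6-methoxyphenoxy}-1-{4-[(tert-butyldimethylsilyl)oxy]-3,5-dimethoxyphenyl}propan-1-ol | C[C@H](Oc1c(O[Si](C)(C)C(C)(C)C)cc(Br)cc1OC)C(O)c1cc(OC)c(O[Si](C)(C)C(C)(C)C)c(OC)c1
F7 | step 6 | (2S)-2-{4-bromo-2-[(tert-butyldimethylsilyl)oxy]-6-methoxyphenoxy}propan-1-ol | C[C@H](Oc1c(O[Si](C)(C)C(C)(C)C)cc(Br)cc1OC)CO
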